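## Retrosynthetic overview

1. Target ⇒ spiro trienol: last-step anti, Markovnikov bromochlorination of the ring B alkene (C4–Br, C3–Cl).
2. Spiro trienol ⇒ ring A aldehyde + C5 bis-allylic fragment: one-pot palladium-catalysed amphiphilic (4+2) spiroannulation. C5–C6 forms first (asymmetric allylic alkylation, sets spiro C6), then C1–C2 (indium umpolung carbonyl allylation, sets C1).
3. Ring A aldehyde ⇒ nitrile ⇒ acyclic 1,5-enyne: gold-catalysed brominative 6-endo cyclisation (C8–C9 bond, C10–Br).
4. 1,5-Enyne ⇒ 3-chloro-3-methylbut-1-yne + isopropylidenemalononitrile: copper-catalysed propargylic substitution (C6–C11), then loss of one nitrile.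
5. Ring A is formed first, ring B second; the C5 fragment is made separately from prenol in three steps.

Assumption: 1, 2 and 7 are bought. Target numbering is C1 (CHOH), C3 (CClMe), C4 (CHBr), C6 (spiro), C7–C11 (ring A, C10–Br, C11 gem-dimethyl). The sense of induction in step 8 is assigned by analogy, and the ligand enantiomer used is the one that gives R at C6.

## Route

Step 1
Reactants: 1 3-chloro-3-methylbut-1-yne; 2 2-(propan-2-ylidene)propanedinitrile
Product: 3 2-(2-methylbut-3-yn-2-yl)-2-(prop-1-en-2-yl)propanedinitrile
Conditions: CuCl (5 mol%), i-Pr2NEt (1.5 equiv), MeCN, 0 °C to rt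
Reagents that add atoms: none
Why: Copper-catalysed propargylic substitution through a copper acetylide/allenylidene, in which the dicyano-stabilised carbanion of 2 attacks the tertiary propargylic carbon by its α-carbon (the kinetic, deconjugative mode of alkylidene malononitrile anions), joining C6 to C11 without forming a stereocentre.

Step 2
Reactants: 3 2-(2-methylbut-3-yn-2-yl)-2-(prop-1-en-2-yl)propanedinitrile
Product: 4 3,3-dimethyl-2-(prop-1-en-2-yl)pent-4-ynenitrile (racemic)
Conditions: PhMgBr (2.2 equiv), THF, −20 °C to rt; then aq NH4Cl, −78 °C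
Reagents that add atoms: none
Why: Transnitrilation (retro-Thorpe fragmentation): PhMgBr adds to one nitrile and the adduct expels the allyl- and cyano-stabilised carbanion as benzonitrile (one equivalent is consumed by the alkyne C–H), and cold α-protonation gives the deconjugated nitrile as a racemate whose α-centre is erased again in step 8.

Step 3
Reactants: 4 3,3-dimethyl-2-(prop-1-en-2-yl)pent-4-ynenitrile
Product: 5 5-bromo-2,6,6-trimethylcyclohexa-2,4-diene-1-carbonitrile (racemic)
Conditions: Ph3PAuNTf2 (5 mol%), N-bromosuccinimide (1.05 equiv), CH2Cl2, −20 to 0 °C, dark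
Reagents that add atoms: N-bromosuccinimide, O=C1CCC(=O)N1Br
Why: Gold-catalysed 6-endo-dig cycloisomerisation of a 1,5-enyne with a 1,1-disubstituted alkene: the isopropenyl CH2 attacks the terminal alkyne carbon (C8–C9 bond), the tertiary cation loses H-8 to give the conjugated diene, and the C10 vinylgold is intercepted by N-bromosuccinimide (bromodeauration) faster than by the proton; no new stereocentre arises.

Step 4
Reactants: 5 5-bromo-2,6,6-trimethylcyclohexa-2,4-diene-1-carbonitrile
Product: 6 5-bromo-2,6,6-trimethylcyclohexa-2,4-diene-1-carbaldehyde (racemic)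
Conditions: i-Bu2AlH (1.3 equiv), CH2Cl2, −78 °C; then aq potassium sodium tartrate
Reagents that add atoms: water, O
Why: Standard i-Bu2AlH half-reduction of a nitrile and hydrolysis to the aldehyde; the vinyl bromide is inert at −78 °C and the racemic α-centre does not matter because it is enolised in step 8.

Step 5
Reactants: 7 3-methylbut-2-en-1-ol
Product: 8 methyl 3-methylbut-2-en-1-yl carbonate
Conditions: ClCO2Me, pyridine, CH2Cl2, 0 °C
Reagents that add atoms: methyl chloroformate, COC(=O)Cl
Why: Simple acylation of a primary allylic alcohol with a chloroformate, installing the leaving group for the later allylic alkylation.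

Step 6
Reactants: 8 methyl 3-methylbut-2-en-1-yl carbonate
Product: 9 (2E)-4-hydroxy-3-methylbut-2-en-1-yl methyl carbonate
Conditions: SeO2 (0.3 equiv), t-BuOOH (2.5 equiv), CH2Cl2, rt
Reagents that add atoms: tert-butyl hydroperoxide, CC(C)(C)OO
Why: Riley allylic oxidation (ene reaction then [2,3]-sigmatropic shift), which on a trisubstituted alkene oxidises the methyl group trans to the chain and so gives the (E)-allylic alcohol.

Step 7
Reactants: 9 (2E)-4-hydroxy-3-methylbut-2-en-1-yl methyl carbonate
Product: 10 (2E)-4-[(methoxycarbonyl)oxy]-2-methylbut-2-en-1-yl benzoate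
Conditions: BzCl, Et3N, DMAP (cat.), CH2Cl2, 0 °C
Reagents that add atoms: benzoyl chloride, O=C(Cl)c1ccccc1
Why: DMAP-catalysed benzoylation; the benzoate masks the alcohol during the first stage of step 8 and is the slower-ionising allylic ester used in the second stage.

Step 8
Reactants: 6 5-bromo-2,6,6-trimethylcyclohexa-2,4-diene-1-carbaldehyde; 10 (2E)-4-[(methoxycarbonyl)oxy]-2-methylbut-2-en-1-yl benzoate
Product: 12 (1S,6R)-10-bromo-3,7,11,11-tetramethylspiro[5.5]undeca-3,7,9-trien-1-ol, via allylated aldehyde 11 (not isolated)
Conditions: Pd2(dba)3 (2.5 mol%), (S)-(CF3)3-t-BuPHOX (6 mol%), toluene, 25 °C; then InI (1.5 equiv), Pd(PPh3)4 (5 mol%), THF, high dilution, 25 to 40 °C; aq NH4Cl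
Reagents that add atoms: none
Why: Proposed new method: a one-pot amphiphilic (4+2) spiroannulation in which zerovalent palladium first ionises the carbonate end of 10 (the benzoate end is slower), the methoxide set free deprotonates 6 to its cross-conjugated trienolate, and inner-sphere C–C bond formation at the α-carbon inside the chiral PHOX pocket makes the C5–C6 bond and sets the quaternary C6 as R (Tsuji–Trost asymmetric allylic alkylation of a prochiral enolate); InI then reduces the second π-allylpalladium (from the benzoate end) to a trivalent allylindium that, through its secondary σ-isomer, adds by its γ-carbon to the aldehyde in a chelated bicyclo[2.2.2]-like transition state, closing ring B (C1–C2 bond, cis ring alkene) with the hydroxyl cis to the bulkier gem-dimethyl arm (1S), while the hindered C10 vinyl bromide adds to palladium more slowly than either allylic ester ionises; the closest known reactions are the palladium/InI umpolung allylation of aldehydes with allylic esters and the amphiphilic (3+2) bis-allylation of aldehydes with 2-methylenepropane-1,3-diol derivatives.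

Step 9
Reactants: 12 (1S,6R)-10-bromo-3,7,11,11-tetramethylspiro[5.5]undeca-3,7,9-trien-1-ol
Product: 13 (1S,3S,4S,6R)-4,10-dibromo-3-chloro-3,7,11,11-tetramethylspiro[5.5]undeca-7,9-dien-1-ol
Conditions: n-Bu4NBrCl2 (1.1 equiv), CH2Cl2, −78 to −40 °C
Reagents that add atoms: tetrabutylammonium dichlorobromate, CCCC[N+](CCCC)(CCCC)CCCC.[Cl-].BrCl
Why: Electrophilic anti, Markovnikov bromochlorination: in the preferred half-chair of ring B (C11 equatorial, C7 and the hydroxyl axial) the bromonium forms on the face syn to the hydroxyl because the other face of C4 is shielded by the axial C7 arm, and chloride opens it at the tertiary C3 from the opposite face (axial attack on the other bromonium is blocked by the axial hydroxyl), giving 3S,4S as the trans-diequatorial dihalide that reversible re-ionisation through the bromonium also favours, while the hindered, bromine-deactivated ring A diene reacts more slowly.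

## Compound list

1 | 3-chloro-3-methylbut-1-yne | CC(C)(Cl)C#C | starting material
2 | 2-(propan-2-ylidene)propanedinitrile | CC(C)=C(C#N)C#N | starting material
3 | 2-(2-methylbut-3-yn-2-yl)-2-(prop-1-en-2-yl)propanedinitrile | CC(=C)C(C#N)(C#N)C(C)(C)C#C | intermediate
4 | 3,3-dimethyl-2-(prop-1-en-2-yl)pent-4-ynenitrile (racemic) | CC(=C)C(C#N)C(C)(C)C#C | intermediate
5 | 5-bromo-2,6,6-trimethylcyclohexa-2,4-diene-1-carbonitrile (racemic) | CC1=CC=C(Br)C(C)(C)C1C#N | intermediate
6 | 5-bromo-2,6,6-trimethylcyclohexa-2,4-diene-1-carbaldehyde (racemic) | CC1=CC=C(Br)C(C)(C)C1C=O | intermediate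
7 | 3-methylbut-2-en-1-ol | CC(C)=CCO | starting material
8 | methyl 3-methylbut-2-en-1-yl carbonate | COC(=O)OCC=C(C)C | intermediate
9 | (2E)-4-hydroxy-3-methylbut-2-en-1-yl methyl carbonate | COC(=O)OC/C=C(\C)CO | intermediate
10 | (2E)-4-[(methoxycarbonyl)oxy]-2-methylbut-2-en-1-yl benzoate | COC(=O)OC/C=C(\C)COC(=O)c1ccccc1 | intermediate
11 | (2E)-4-[(1R)-5-bromo-1-formyl-2,6,6-trimethylcyclohexa-2,4-dien-1-yl]-2-methylbut-2-en-1-yl benzoate (not isolated) | CC1=CC=C(Br)C(C)(C)[C@@]1(C=O)C/C=C(\C)COC(=O)c1ccccc1 | intermediate
12 | (1S,6R)-10-bromo-3,7,11,11-tetramethylspiro[5.5]undeca-3,7,9-trien-1-ol | CC1=CC=C(Br)C(C)(C)[C@@]12CC=C(C)C[C@@H]2O | intermediate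
13 | (1S,3S,4S,6R)-4,10-dibromo-3-chloro-3,7,11,11-tetramethylspiro[5.5]undeca-7,9-dien-1-ol | CC1=CC=C(Br)C(C)(C)[C@@]12C[C@H](Br)[C@@](C)(Cl)C[C@@H]2O | target

## Step count and risks

Total steps: 9. Longest linear sequence: 6 (steps 1, 2, 3, 4, 8, 9), which is two thirds of the total. The second branch (steps 5–7) is made in parallel and joins at step 8.

The three steps most likely to fail:

**Step 8 (the new annulation).** It may fail by γ-allylation of the trienolate, low enantioselectivity, or no 6-ring closure of the allylindium. The fallback uses known reactions only, sets out from 6 and comes back at 12. Palladium-catalysed asymmetric α-allylation of the α-branched aldehyde with allyl alcohol under chiral phosphate counter-anion/enamine catalysis (Pd(PPh3)4, (S)-TRIP, benzhydrylamine, toluene, 40 °C, then aq HCl) gives (1R)-5-bromo-2,6,6-trimethyl-1-(prop-2-en-1-yl)cyclohexa-2,4-diene-1-carbaldehyde F1. Reagent-controlled Brown methallylation with B-methallyldiisopinocampheylborane (Et2O, −78 °C; NaOH, H2O2) gives (1S)-1-[(1R)-5-bromo-2,6,6-trimethyl-1-(prop-2-en-1-yl)cyclohexa-2,4-dien-1-yl]-3-methylbut-3-en-1-ol F2. Ring-closing metathesis with the second-generation Grubbs catalyst (CH2Cl2, 40 °C) joins the allyl and methallyl groups to close ring B and give 12.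

**Step 9 (facial selectivity of the bromochlorination).** The required adduct cannot form by a chair-like diaxial opening without placing C11 axial, so the outcome rests on the steric and reversibility arguments given in the step; bromoether formation from the other bromonium and attack on the diene are further risks. The fallback sets out from 12 and comes back at 13 by splitting the addition in two. N-bromosuccinimide in wet acetone at 0 °C gives the bromohydrin (1S,3S,4S,6R)-4,10-dibromo-3,7,11,11-tetramethylspiro[5.5]undeca-7,9-diene-1,3-diol F3; water in large excess captures the bromonium at the tertiary carbon, and the diastereomers can be separated at this stage. Dry HCl in CH2Cl2 at −20 °C then replaces only the tertiary hydroxyl by chloride with retention, through neighbouring-group participation of the bromine, giving 13.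

**Step 1 (α- versus γ-attack of the vinylogous carbanion, two fully substituted carbons joined).** The fallback sets out from 2 and comes back at 4, making the C6–C11 bond by conjugate addition so that its position is unambiguous. Ethynylmagnesium bromide (THF, 0 °C) adds 1,4 to 2 to give 2-(2-methylbut-3-yn-2-yl)propanedinitrile F4. PhMgBr transnitrilation gives 3,3-dimethylpent-4-ynenitrile F5. LiN(i-Pr)2 (2 equiv) then acetone gives 2-(2-hydroxypropan-2-yl)-3,3-dimethylpent-4-ynenitrile F6. Dehydration with SOCl2/pyridine gives mainly the conjugated nitrile 3,3-dimethyl-2-(propan-2-ylidene)pent-4-ynenitrile F7. Deprotonation with LiN(i-Pr)2 and kinetic α-protonation (AcOH, −78 °C) deconjugates it to 4.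

## Further compounds

F1 | step 8 | (1R)-5-bromo-2,6,6-trimethyl-1-(prop-2-en-1-yl)cyclohexa-2,4-diene-1-carbaldehyde | CC1=CC=C(Br)C(C)(C)[C@@]1(C=O)CC=C
F2 | step 8 | (1S)-1-[(1R)-5-bromo-2,6,6-trimethyl-1-(prop-2-en-1-yl)cyclohexa-2,4-dien-1-yl]-3-methylbut-3-en-1-ol | CC1=CC=C(Br)C(C)(C)[C@]1(CC=C)[C@@H](O)CC(C)=C
F3 | step 9 | (1S,3S,4S,6R)-4,10-dibromo-3,7,11,11-tetramethylspiro[5.5]undeca-7,9-diene-1,3-diol | CC1=CC=C(Br)C(C)(C)[C@@]12C[C@H](Br)[C@@](C)(O)C[C@@H]2O
F4 | step 1 | 2-(2-methylbut-3-yn-2-yl)propanedinitrile | C#CC(C)(C)C(C#N)C#N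
F5 | step 1 | 3,3-dimethylpent-4-ynenitrile | C#CC(C)(C)CC#N
F6 | step 1 | 2-(2-hydroxypropan-2-yl)-3,3-dimethylpent-4-ynenitrile (racemic) | C#CC(C)(C)C(C#N)C(C)(C)O
F7 | step 1 | 3,3-dimethyl-2-(propan-2-ylidene)pent-4-ynenitrile | CC(C)=C(C#N)C(C)(C)C#C
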